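**Assumption:** Plagilin has no stereocentres, and its biaryl axis (2,2'-dialkyl, 6,6'-H) rotates freely, so the "single enantiomer" is simply the achiral compound as drawn; no stereocontrol is needed.

## Retrosynthetic overview

1. The obvious route (Ullmann homocoupling of a 6-bromo-aldehyde, then double Wittig and hydrogenation, or halogenate-and-couple a preformed bibenzyl) is avoided.
2. Key step: halide-free oxidative C–H/C–H dehydrodimerisation of a 4-bromocatechol ketal. The bromine blocks the second para position (no triphenylene trimer) and is kept as the handle for the arms.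
3. Both complete arms are then installed in one two-fold B-alkyl Suzuki coupling (sp3–sp2) with hydroborated 3-vinylanisole. The arms go on after the biaryl bond because a preformed bibenzyl would cyclise to a 9,10-dihydrophenanthrene under oxidative coupling.
4. Catechols are masked as acetonides, which are cleaved by aqueous acid without touching the two anisole methyl ethers.
5. Ring formation: none. All four benzene rings are purchased; only the two temporary dioxole rings are made (step 1) and opened (step 5).

## Route

**Step 1**
Reactants: 1, 4-bromocatechol (4-bromobenzene-1,2-diol)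
Product: 2, 5-bromo-2,2-dimethyl-1,3-benzodioxole
Conditions: 2,2-dimethoxypropane (3 equiv), p-TsOH·H2O (2 mol%), toluene, reflux, MeOH removed through a Soxhlet of 4 Å MS
Reagents that add atoms: 2,2-dimethoxypropane, COC(C)(C)OC (supplies the CMe2 unit)
Why: Acid-catalysed transketalisation of a catechol, driven by removal of methanol; no stereocentre is formed.

**Step 2**
Reactants: 2, 5-bromo-2,2-dimethyl-1,3-benzodioxole (2 molecules)
Product: 3, 6,6'-dibromo-2,2,2',2'-tetramethyl-5,5'-bi(1,3-benzodioxole) (biaryl bond ortho to each Br and para to a ring oxygen)
Conditions: MoCl5 (2.1 equiv), CH2Cl2, 0 °C, 30 min; quench with sat. aq. NaHCO3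
Reagents that add atoms: none
Why: Oxidative (Scholl-type, radical-cation) dehydrodimerisation of an electron-rich catechol ether, which couples at the only free position para to oxygen (C6). The ortho bromines twist the product biaryl and raise its oxidation potential, which stops over-oxidation; aryl bromides and catechol ketals are both known to survive MoCl5 at 0 °C.

**Step 3**
Reactants: 4, 3-vinylanisole (1-ethenyl-3-methoxybenzene), 2.6 equiv relative to 3
Product: 5, B-[2-(3-methoxyphenyl)ethyl]-9-borabicyclo[3.3.1]nonane, used in situ
Conditions: 9-BBN (0.5 M in THF, 2.7 equiv), THF, 0 °C to rt, 5 h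
Reagents that add atoms: 9-BBN, [H]B1C2CCCC1CCC2
Why: Anti-Markovnikov hydroboration of a styrene; 9-BBN places boron on the terminal carbon with about 98:2 selectivity.

**Step 4**
Reactants: 3, dibromobiaryl bis-acetonide (1 equiv); 5, alkyl-9-BBN (about 2.6 equiv, solution from step 3)
Product: 6, 6,6'-bis[2-(3-methoxyphenyl)ethyl]-2,2,2',2'-tetramethyl-5,5'-bi(1,3-benzodioxole)
Conditions: Pd(OAc)2 (5 mol%), SPhos (10 mol%), degassed 3 M aq. K3PO4 (6 equiv), THF/H2O, 65 °C, 16 h; then NaBO3 work-up to remove borane residues
Reagents that add atoms: none (all product atoms come from 3 and 5)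
Why: Two-fold B-alkyl Suzuki–Miyaura coupling; a bulky, electron-rich biarylphosphine promotes oxidative addition into the hindered, electron-rich C–Br bonds and makes reductive elimination faster than β-hydride elimination. Acetonides and methyl ethers are inert to the basic conditions.

**Step 5**
Reactants: 6, bis-acetonide of plagilin
Product: 7, plagilin, 2,2'-bis[2-(3-methoxyphenyl)ethyl]biphenyl-4,4',5,5'-tetraol
Conditions: TFA/H2O (9:1), degassed, Ar, 0 °C to rt, 4 h; concentrate, chromatograph under Ar
Reagents that add atoms: none (water supplies only H to the product; its oxygen leaves in acetone)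
Why: Acid hydrolysis of the catechol isopropylidene ketals; aryl methyl ethers are stable to aqueous TFA, so only the four catechol OH groups are released.

## Compound list

1 | 4-bromocatechol | Oc1ccc(Br)cc1O | starting material
2 | 5-bromo-2,2-dimethyl-1,3-benzodioxole | CC1(C)Oc2ccc(Br)cc2O1 | intermediate
3 | 6,6'-dibromo-2,2,2',2'-tetramethyl-5,5'-bi(1,3-benzodioxole) | CC1(C)Oc2cc(Br)c(cc2O1)-c1cc2OC(C)(C)Oc2cc1Br | intermediate
4 | 3-vinylanisole | C=Cc1cccc(OC)c1 | starting material
5 | B-[2-(3-methoxyphenyl)ethyl]-9-BBN | COc1cccc(CCB2C3CCCC2CCC3)c1 | intermediate (in situ)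
6 | 6,6'-bis[2-(3-methoxyphenyl)ethyl]-2,2,2',2'-tetramethyl-5,5'-bi(1,3-benzodioxole) | COc1cccc(CCc2cc3OC(C)(C)Oc3cc2-c2cc3OC(C)(C)Oc3cc2CCc2cccc(OC)c2)c1 | intermediate
7 | plagilin | COc1cccc(CCc2cc(O)c(O)cc2-c2cc(O)c(O)cc2CCc2cccc(OC)c2)c1 | target (achiral)

## Summary

Total step count: 5 (steps 3 and 4 run in one pot).
Longest linear sequence: 4 steps (1 → 2 → 3 → 6 → 7); step 3 is a one-step side branch.

Steps most likely to fail, with fallbacks:

1. **Step 2 (oxidative dehydrodimerisation).** Risks are ring chlorination, ketal cleavage by HCl/Mo species, or stalled conversion. Fallback: make 3 without an oxidant by the aryne/halogen-transfer route. Dibrominate catechol acetonide to 5,6-dibromo-2,2-dimethyl-1,3-benzodioxole and treat with 0.5 equiv n-BuLi in THF at −78 °C; the aryllithium adds to the in situ aryne and the adduct picks up bromine to give the 2,2'-dibromobiaryl.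
2. **Step 4 (double B-alkyl Suzuki at two hindered, electron-rich ortho positions).** Risks are mono-coupling, hydrodebromination and β-hydride elimination. Fallback: two-fold Sonogashira coupling of 3 with 3-ethynylanisole, then H2, Pd/C to saturate both alkynes, then step 5.
3. **Step 5 (release of an air-sensitive bis-catechol).** Risks are incomplete hydrolysis, acetone recombination and oxidation to quinone or dibenzofuran products. Fallback: change the protecting group from the start to the diphenylmethylene ketal (4-bromocatechol + Ph2CCl2), carry it through the same sequence, and remove it at the end by neutral hydrogenolysis (H2, Pd/C), which leaves the methyl ethers intact and avoids acid.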